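I wanted one ratio for each flask: the time it stayed hot over the time its charge of Z needs to vanish.

| flask | Z | temperature | remark | time |
|---|---|---|---|---|
| violet | 0.025 M | 50 °C | run made earlier |  |
| green | 0.038 M | 83 °C | run made earlier |  |
| birch | 0.050 M | 95 °C |  | 2.0 h |
| oak | 0.050 M | 65 °C |  | 2.0 h |
| larch | 0.050 M |  | at 95 °C until 80 min, from then on at 35 °C | 2.0 h |
| maple | 0.050 M | 35 °C |  | 2.0 h |

| run | time / h | X / % | Z / % |
|---|---|---|---|
| violet | 3.00 | 7 | 87 |
| violet | 6.00 | 11 | 77 |
| violet | 10.0 | 28 | 69 |
| violet | 12.0 | 30 | 60 |
| violet | 15.0 | 45 | 46 |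
| green | 0.250 | 9 | 94 |
| green | 0.417 | 13 | 85 |
| green | 0.833 | 33 | 65 |
| green | 1.50 | 56 | 41 |
| green | 2.50 | 100 | 2 |

(scatter of a reading: 2 percentage points)

* the best flask by amount of X, in percent of the Z charged; "all alike" if 1.5 percentage points covers them all (birch / oak / larch / maple / all alike)
* amount of X at the end, in percent of the Z charged, birch
* amount of X at the end, in percent of the Z charged, oak
* amount of X at the end, in percent of the Z charged, larch
* amount of X at the end, in percent of the Z charged, maple

- as a solid, counted per litre of solution: Z
- steps under discussion: Q + 2 X -> 3 X; Q -> X; Z <-> Q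
- at the start none of Z is in solution
- what has only dissolved of Z counts as not reacted

Was dissolved Q a store or a correction? In the violet run, X and Z together missed the charge by 8.00% on average; in the green run the mean miss was 0.400%, but that mean nets misses of both signs. So I took Q as a correction of some points, and the loss of Z as an upper estimate of the gain of X.

How fast did the solid go? Z fell roughly in a straight line, a zero-order loss, and between the last two green readings I read a pace of 0.0148 M h⁻¹. The violet run read 8.542 × 10⁻⁴ M h⁻¹, slower. Birch and larch start hotter than green, so I took the green pace as their floor. The charge over that pace gave 3.37 h, the clearing time, as my upper limit.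

Would larch clear before its change? The ratio of 80 min to the clearing time is 39.5%, so my own reckoning put X at the change between that share and full conversion. At the violet pace, I reckoned the cold remainder at about 1.14%. Birch stays hot longer, so I ranked it first.

The forecast named birch, with birch 100%, oak 11%, larch 96% and maple 0.7%. It used 0.038 M/h at the higher temperature and said: “Larch is therefore nearly finished at the switch”.

The flasks gave birch as best, with birch >99.9%, oak 12.0%, larch 66.6% and maple 0.318%.

    Q + 2 X → 3 X (k = 0.310 L² mol⁻² s⁻¹, Ea = 57.0 kJ mol⁻¹)
    Q → X (k = 1.20 × 10⁻⁵ s⁻¹, Ea = 106 kJ mol⁻¹)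
    Z ⇌ Q, rate k3*(cs3 - [Q]) while solid is left; crystals form when [Q] > cs3 (solubility = 1.90 mM, k = 0.00480 s⁻¹)
    (constants at 35 °C)

Larch stood at Z 35.4% and X 63.9% after 1.33 h, a hot pace of 0.0242 M h⁻¹, faster than my floor. At that pace its clearing time is 2.07 h, longer than the hot stretch, and larch ended with Z 29.9%. The neighbouring flask is larch with 0.013 M of Z. My clearing time, scaled to that charge, becomes 52.6 min, shorter than the hot stretch, and larch's pace gives 32.2 min. That neighbour ended with X 100% and 0% of its Z still there.

All runs come from a simulation with constants of no real substance, noise included.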